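**Strategy.** The crowded C3'–C6'' biaryl bond is never made by coupling. Ring B of the 4'-methoxyflavone unit is grown around it instead. Ring B carries the future C2 at C1', ring A of the second flavone at C3' and OMe at C4'. This 1,3,4-pattern is what methyl coumalate (C1', C2', C5', C6', ester carbon) gives with an aryl ketene dimethyl acetal (C3', C4'). One heating forms C2'–C3' and C4'–C5', closes ring B, and aromatizes it by loss of CO2 and methanol. The precursor is the ketene acetal of a symmetric 2,6-bis(benzyloxy)phenyl ring. Its para oxygen bears MOM, which survives base and heat and later marks the oxygen that becomes O1''.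

Key step: step 5

Assumption: the C3'–C6'' axis has no descriptor in the target SMILES and is treated as configurationally unassigned, so nothing in the route aims at atroposelection.

Step 1
Reactants: 1 3,5-bis(benzyloxy)phenol
Product: 3 2,6-bis(benzyloxy)-4-hydroxybenzaldehyde, via aryl iminium chloride 2 (not isolated)
Conditions: POCl3, DMF, MeCN, 0 °C to rt; then ice-water
Reagents that add atoms: N,N-dimethylformamide, CN(C)C=O; water, O
Why: Vilsmeier–Haack formylation: the chloroiminium electrophile should attack this phloroglucinol-type ring chiefly at C4 (para to the free hydroxyl, between the two ethers), as it does in 3,5-dimethoxyphenol, water then hydrolyses iminium salt 2, and the minor chelated ortho-hydroxy isomer is less polar and can be removed by crystallization or chromatography.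

Step 2
Reactants: 3 2,6-bis(benzyloxy)-4-hydroxybenzaldehyde
Product: 4 2,6-bis(benzyloxy)-4-(methoxymethoxy)benzaldehyde
Conditions: MOMCl, iPr2NEt, CH2Cl2, 0 °C to rt
Reagents that add atoms: chloromethyl methyl ether, COCCl
Why: Base-mediated O-alkylation (MOM ether formation) of the only free phenol, which is acidified by the para formyl group; an acetal is preferred to a silyl ether because it is inert to the amide and alkoxide bases, the prolonged heating and the lithium enolate chemistry ahead, and it leaves in the same acid treatment that closes the first pyranone.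

Step 3
Reactants: 5 chlorodiphenylphosphine; 6 trimethyl orthoformate
Product: 7 (dimethoxymethyl)diphenylphosphine oxide
Conditions: neat 6 (excess), N2, rt to 80 °C
Reagents that add atoms: none
Why: Michaelis–Arbuzov-type reaction: trivalent phosphorus captures the dimethoxymethyl cation equivalent of the orthoformate and chloride removes a methyl group from the methoxyphosphonium stage, a known way to (dialkoxymethyl)diphenylphosphine oxides.

Step 4
Reactants: 7 (dimethoxymethyl)diphenylphosphine oxide; 4 2,6-bis(benzyloxy)-4-(methoxymethoxy)benzaldehyde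
Product: 9 1,3-bis(benzyloxy)-2-(2,2-dimethoxyethenyl)-5-(methoxymethoxy)benzene (the aryl ketene dimethyl acetal), via hydroxy phosphine oxide adduct 8 (not isolated)
Conditions: LiN(iPr)2, THF, −100 °C; add 4, −100 to −78 °C; then KOtBu, −78 °C to rt; acid-free work-up (pentane, cold aq NaHCO3, basic alumina), used crude
Reagents that add atoms: none
Why: Horner–Wittig olefination: the lithiated phosphine oxide, kept very cold because it is thermally fragile, adds to the aldehyde to give adduct 8, and exchange of lithium for potassium triggers syn elimination of diphenylphosphinate, the established route from aldehydes to ketene O,O-acetals, with no alkene geometry to control because the acetal carbon bears two identical OMe groups.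

Step 5
Reactants: 9 the aryl ketene dimethyl acetal; 10 methyl coumalate
Product: 13 methyl 3-[2,6-bis(benzyloxy)-4-(methoxymethoxy)phenyl]-4-methoxybenzoate, via bridged lactone 11 (not isolated), via dimethoxycyclohexadiene 12 (not isolated)
Conditions: 10 (2 equiv), toluene (ca. 1 M), 4 Å MS, base-washed sealed tube, 110 to 140 °C; then DBU (cat.), 60 °C, if 12 persists
Reagents that add atoms: none
Why: This is an inverse-electron-demand Diels–Alder reaction of a 2-pyranone: the electron-rich CH(aryl) terminus of 9 attacks C6 of 10, the position vinylogous to both the C5 ester and the lactone carbonyl, while the C(OMe)2 terminus joins C3, either in one highly asynchronous event or through a short-lived zwitterion, to give bridged lactone 11. Cycloreversion of 11 expels CO2 and leaves diene 12, whose ring C–H next to the aryl group is gamma to the ester and therefore acidic, so methanol departs on heating or on the DBU finish and aromaticity makes the sequence irreversible. The closest known chemistry is the reaction of methyl coumalate with simple ketene acetals, which delivers 4-alkoxybenzoates by the same three events; a ketene acetal whose aryl group has two ortho ethers is untested and should be slower, which is why 10 is used in excess, the solution is concentrated and sieves take up methanol. Ring B is closed as a six-membered carbocycle by intermolecular [4+2] union of the four diene carbons of 10 and the two alkene carbons of 9, which makes C2'–C3' and C4'–C5'. The stereocentres of 11 and 12 are erased on aromatization, so none needs control. The one selectivity required is regiochemical and is secured by the matched polarization of the partners, which places the aryl group meta and the methoxy group para to the ester, while the C3'–C6'' bond is already present as the vinyl–aryl bond of 9.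

Step 6
Reactants: 13 methyl 3-[2,6-bis(benzyloxy)-4-(methoxymethoxy)phenyl]-4-methoxybenzoate; 14 1-[2,4-bis(benzyloxy)-6-hydroxyphenyl]ethanone
Product: 15 1-[2,4-bis(benzyloxy)-6-hydroxyphenyl]-3-{3-[2,6-bis(benzyloxy)-4-(methoxymethoxy)phenyl]-4-methoxyphenyl}propane-1,3-dione
Conditions: 14 (1.3 equiv), LiN(SiMe3)2 (4 equiv), THF, −78 to 0 °C; add 13, 0 to 50 °C; AcOH quench
Reagents that add atoms: none
Why: Crossed Claisen condensation: the dilithio dianion of 14 (phenoxide plus methyl ketone enolate) is acylated at carbon by the unhindered, non-enolizable ester of 13 and the equilibrium is pulled forward by deprotonation of the 1,3-diketone, the classical ester route to flavone diketones, with benzyl and MOM ethers inert.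

Step 7
Reactants: 15 the 1,3-diketone
Product: 16 5,7-bis(benzyloxy)-2-{3-[2,6-bis(benzyloxy)-4-hydroxyphenyl]-4-methoxyphenyl}-4H-chromen-4-one
Conditions: HCl (ca. 1 M), MeOH–THF, 55 °C
Reagents that add atoms: none
Why: Acid-catalysed cyclodehydration of an o-hydroxyaryl 1,3-diketone (6-exo-trig addition of the phenol to the aroyl carbonyl, then loss of water) builds the pyranone of unit 1, and the same acid transfers the MOM acetal to methanol, whereas benzyl aryl ethers need far stronger acid.

Step 8
Reactants: 16 the flavone phenol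
Product: 17 5,7-bis(benzyloxy)-2-{3-[2,6-bis(benzyloxy)-4-hydroxy-3-iodophenyl]-4-methoxyphenyl}-4H-chromen-4-one
Conditions: NIS (1.0 equiv), MeCN–CH2Cl2, −20 to 0 °C, dark
Reagents that add atoms: N-iodosuccinimide, O=C1CCC(=O)N1I
Why: Electrophilic aromatic iodination: the free phenol ring with two further ether donors is by far the most nucleophilic arene, its para position is blocked by ring B and its two ortho positions are equivalent, so one equivalent of NIS at low temperature should give a single monoiodide without any Lewis acid that could strip the neighbouring benzyl ether and blur which oxygen closes the second pyranone.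

Step 9
Reactants: 17 the iodophenol; 18 1-(benzyloxy)-4-ethynylbenzene
Product: 21 5,7-bis(benzyloxy)-6-{5-[5,7-bis(benzyloxy)-4-oxo-4H-chromen-2-yl]-2-methoxyphenyl}-2-[4-(benzyloxy)phenyl]-4H-chromen-4-one, via ynone 19 (not isolated), via enaminone 20 (not isolated)
Conditions: PdCl2(dppf) (5 mol %), CO (5 bar), 18 (1.5 equiv), Et2NH–DMF, 90 °C
Reagents that add atoms: carbon monoxide, [C-]#[O+]
Why: Carbonylative Sonogashira coupling with annulation, the known one-pot flavone synthesis from o-iodophenols, terminal arylacetylenes and CO: oxidative addition, CO insertion (favoured at a doubly ortho-substituted aryl–palladium bond) and alkynylation give ynone 19, diethylamine adds to give enaminone 20, and the neighbouring phenol displaces the amine in a 6-endo sense, which avoids the aurone and fixes O1'' on the oxygen para to the biaryl bond, hence the 6''-linkage.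

Step 10
Reactants: 21 the pentabenzyl biflavone
Product: 22 6-[5-(5,7-dihydroxy-4-oxo-4H-chromen-2-yl)-2-methoxyphenyl]-5,7-dihydroxy-2-(4-hydroxyphenyl)-4H-chromen-4-one (target)
Conditions: H2 (1 atm), Pd/C, THF–MeOH, rt
Reagents that add atoms: none
Why: Catalytic hydrogenolysis of the five benzyl aryl ethers; the aryl methyl ether, the two aryl-conjugated pyranone C2=C3 bonds and the biaryl should not be touched at one atmosphere and room temperature, so the 4'-OMe group remains the only ether.

**Compound list**

1 | 3,5-bis(benzyloxy)phenol | Oc1cc(OCc2ccccc2)cc(OCc2ccccc2)c1 | starting material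
2 | [2,6-bis(benzyloxy)-4-hydroxybenzylidene]dimethyliminium chloride | C[N+](C)=Cc1c(OCc2ccccc2)cc(O)cc1OCc1ccccc1.[Cl-] | intermediate
3 | 2,6-bis(benzyloxy)-4-hydroxybenzaldehyde | O=Cc1c(OCc2ccccc2)cc(O)cc1OCc1ccccc1 | intermediate
4 | 2,6-bis(benzyloxy)-4-(methoxymethoxy)benzaldehyde | O=Cc1c(OCc2ccccc2)cc(OCOC)cc1OCc1ccccc1 | intermediate
5 | chlorodiphenylphosphine | ClP(c1ccccc1)c1ccccc1 | starting material
6 | trimethyl orthoformate | COC(OC)OC | starting material
7 | (dimethoxymethyl)diphenylphosphine oxide | COC(OC)P(=O)(c1ccccc1)c1ccccc1 | intermediate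
8 | 1-[2,6-bis(benzyloxy)-4-(methoxymethoxy)phenyl]-2-(diphenylphosphoryl)-2,2-dimethoxyethanol (racemic; formed as its lithium alkoxide, drawn as the alcohol) | COC(OC)(C(O)c1c(OCc2ccccc2)cc(OCOC)cc1OCc1ccccc1)P(=O)(c1ccccc1)c1ccccc1 | intermediate
9 | 1,3-bis(benzyloxy)-2-(2,2-dimethoxyethenyl)-5-(methoxymethoxy)benzene (aryl ketene dimethyl acetal) | COC(OC)=Cc1c(OCc2ccccc2)cc(OCOC)cc1OCc1ccccc1 | intermediate
10 | methyl coumalate (methyl 2-oxo-2H-pyran-5-carboxylate) | COC(=O)c1ccc(=O)oc1 | starting material
11 | methyl 7-[2,6-bis(benzyloxy)-4-(methoxymethoxy)phenyl]-8,8-dimethoxy-3-oxo-2-oxabicyclo[2.2.2]oct-5-ene-6-carboxylate (racemic, endo/exo mixture, configuration erased later) | O=C1OC2C(C(=O)OC)=CC1C(OC)(OC)C2c1c(OCc2ccccc2)cc(OCOC)cc1OCc1ccccc1 | intermediate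
12 | methyl 3-[2,6-bis(benzyloxy)-4-(methoxymethoxy)phenyl]-4,4-dimethoxycyclohexa-1,5-diene-1-carboxylate (racemic, configuration erased later) | COC(=O)C1=CC(c2c(OCc3ccccc3)cc(OCOC)cc2OCc2ccccc2)C(OC)(OC)C=C1 | intermediate
13 | methyl 3-[2,6-bis(benzyloxy)-4-(methoxymethoxy)phenyl]-4-methoxybenzoate | COC(=O)c1ccc(OC)c(-c2c(OCc3ccccc3)cc(OCOC)cc2OCc2ccccc2)c1 | intermediate
14 | 1-[2,4-bis(benzyloxy)-6-hydroxyphenyl]ethanone | CC(=O)c1c(O)cc(OCc2ccccc2)cc1OCc1ccccc1 | starting material
15 | 1-[2,4-bis(benzyloxy)-6-hydroxyphenyl]-3-{3-[2,6-bis(benzyloxy)-4-(methoxymethoxy)phenyl]-4-methoxyphenyl}propane-1,3-dione | COc1ccc(C(=O)CC(=O)c2c(O)cc(OCc3ccccc3)cc2OCc2ccccc2)cc1-c1c(OCc2ccccc2)cc(OCOC)cc1OCc1ccccc1 | intermediate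
16 | 5,7-bis(benzyloxy)-2-{3-[2,6-bis(benzyloxy)-4-hydroxyphenyl]-4-methoxyphenyl}-4H-chromen-4-one | COc1ccc(-c2cc(=O)c3c(OCc4ccccc4)cc(OCc4ccccc4)cc3o2)cc1-c1c(OCc2ccccc2)cc(O)cc1OCc1ccccc1 | intermediate
17 | 5,7-bis(benzyloxy)-2-{3-[2,6-bis(benzyloxy)-4-hydroxy-3-iodophenyl]-4-methoxyphenyl}-4H-chromen-4-one | COc1ccc(-c2cc(=O)c3c(OCc4ccccc4)cc(OCc4ccccc4)cc3o2)cc1-c1c(OCc2ccccc2)cc(O)c(I)c1OCc1ccccc1 | intermediate
18 | 1-(benzyloxy)-4-ethynylbenzene | C#Cc1ccc(OCc2ccccc2)cc1 | starting material
19 | analogue of 17 with iodine replaced by a 3-[4-(benzyloxy)phenyl]prop-2-ynoyl group (ynone) | COc1ccc(-c2cc(=O)c3c(OCc4ccccc4)cc(OCc4ccccc4)cc3o2)cc1-c1c(OCc2ccccc2)cc(O)c(C(=O)C#Cc2ccc(OCc3ccccc3)cc2)c1OCc1ccccc1 | intermediate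
20 | analogue of 17 with iodine replaced by an (E)-3-[4-(benzyloxy)phenyl]-3-(diethylamino)prop-2-enoyl group (push–pull enaminone, geometry labile) | COc1ccc(-c2cc(=O)c3c(OCc4ccccc4)cc(OCc4ccccc4)cc3o2)cc1-c1c(OCc2ccccc2)cc(O)c(C(=O)/C=C(/N(CC)CC)c2ccc(OCc3ccccc3)cc2)c1OCc1ccccc1 | intermediate
21 | 5,7-bis(benzyloxy)-6-{5-[5,7-bis(benzyloxy)-4-oxo-4H-chromen-2-yl]-2-methoxyphenyl}-2-[4-(benzyloxy)phenyl]-4H-chromen-4-one | COc1ccc(-c2cc(=O)c3c(OCc4ccccc4)cc(OCc4ccccc4)cc3o2)cc1-c1c(OCc2ccccc2)cc2oc(-c3ccc(OCc4ccccc4)cc3)cc(=O)c2c1OCc1ccccc1 | intermediate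
22 | 6-[5-(5,7-dihydroxy-4-oxo-4H-chromen-2-yl)-2-methoxyphenyl]-5,7-dihydroxy-2-(4-hydroxyphenyl)-4H-chromen-4-one (3',6''-biapigenin 4'-methyl ether) | COc1ccc(-c2cc(=O)c3c(O)cc(O)cc3o2)cc1-c1c(O)cc2oc(-c3ccc(O)cc3)cc(=O)c2c1O | target

**Total steps:** 10. **Longest linear sequence:** 9 (steps 1, 2 and 4 to 10); step 3 is a one-step side branch.

**Steps most likely to fail**

1. **Step 5.** The two ortho benzyloxy groups may shield the nucleophilic carbon so strongly that self-reaction of 10 and capture of 9 by released methanol outpace cycloaddition.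
   - The fallback sets out from 4 and comes back at 13. Ring B is bought and the biaryl bond is made by cross-coupling.
   - Baeyer–Villiger oxidation of 4 (mCPBA, NaHCO3, CH2Cl2) should give 2,6-bis(benzyloxy)-4-(methoxymethoxy)phenyl formate F1.
   - Methanolysis (K2CO3, MeOH) should give 2,6-bis(benzyloxy)-4-(methoxymethoxy)phenol F2.
   - Tf2O and pyridine should give 2,6-bis(benzyloxy)-4-(methoxymethoxy)phenyl trifluoromethanesulfonate F3.
   - Suzuki–Miyaura coupling of the triflate with purchased [2-methoxy-5-(methoxycarbonyl)phenyl]boronic acid (Pd(OAc)2, SPhos, K3PO4, toluene–water, 100 °C) should give 13. This ligand system suits tri-ortho-substituted biaryls.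

2. **Step 4.** The lithiated reagent may decompose before it adds to the hindered, electron-rich aldehyde, or the ketene acetal may hydrolyse during isolation.
   - The fallback sets out from 4 and comes back at 13. The olefination is replaced by enolate silylation of a homologated ester, and the methyl ether is installed afterwards.
   - Wittig methoxymethylenation (Ph3P(CH2OMe)Cl, KOtBu, THF) should give 1,3-bis(benzyloxy)-2-(2-methoxyethenyl)-5-(methoxymethoxy)benzene F4.
   - Oxidation of this enol ether with pyridinium chlorochromate (buffered with NaOAc, CH2Cl2) should give methyl [2,6-bis(benzyloxy)-4-(methoxymethoxy)phenyl]acetate F5.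
   - LiN(iPr)2 and TBSCl (THF, −78 °C) should give the methyl tert-butyldimethylsilyl ketene acetal F6.
   - Heating F6 with 10 as in step 5 should give, after loss of CO2 and methanol, methyl 3-[2,6-bis(benzyloxy)-4-(methoxymethoxy)phenyl]-4-(tert-butyldimethylsilyloxy)benzoate F7.
   - TBAF should give methyl 3-[2,6-bis(benzyloxy)-4-(methoxymethoxy)phenyl]-4-hydroxybenzoate F8.
   - MeI and K2CO3 in acetone should then give 13. Any material that lost silanol instead of methanol is already 13.

3. **Step 9.** Aminocarbonylation by diethylamine, direct alkynylation with benzofuran closure, or 5-exo closure may compete with the wanted sequence at this hindered iodide.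
   - The fallback sets out from 17 and comes back at 21. The second pyranone is built stepwise through a chalcone.
   - Stille coupling with tributyl(1-ethoxyvinyl)stannane (Pd(PPh3)4, dioxane, 100 °C) should give the 1-ethoxyvinyl arene F9.
   - Brief treatment with dilute HCl in THF should give the o-hydroxyacetophenone F10.
   - Claisen–Schmidt condensation with purchased 4-(benzyloxy)benzaldehyde (KOH, EtOH–THF, rt) should give the (E)-chalcone F11.
   - Oxidative cyclization (I2 cat., DMSO, 120 °C) should give 21.

**Further compounds**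

F1 | step 5 | 2,6-bis(benzyloxy)-4-(methoxymethoxy)phenyl formate | O=COc1c(OCc2ccccc2)cc(OCOC)cc1OCc1ccccc1
F2 | step 5 | 2,6-bis(benzyloxy)-4-(methoxymethoxy)phenol | Oc1c(OCc2ccccc2)cc(OCOC)cc1OCc1ccccc1
F3 | step 5 | 2,6-bis(benzyloxy)-4-(methoxymethoxy)phenyl trifluoromethanesulfonate | O=S(=O)(Oc1c(OCc2ccccc2)cc(OCOC)cc1OCc1ccccc1)C(F)(F)F
F4 | step 4 | 1,3-bis(benzyloxy)-2-(2-methoxyethenyl)-5-(methoxymethoxy)benzene (E/Z mixture, geometry lost in the next step) | COC=Cc1c(OCc2ccccc2)cc(OCOC)cc1OCc1ccccc1
F5 | step 4 | methyl [2,6-bis(benzyloxy)-4-(methoxymethoxy)phenyl]acetate | COC(=O)Cc1c(OCc2ccccc2)cc(OCOC)cc1OCc1ccccc1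
F6 | step 4 | {2-[2,6-bis(benzyloxy)-4-(methoxymethoxy)phenyl]-1-methoxyethenyloxy}(tert-butyl)dimethylsilane (E/Z mixture, geometry lost on aromatization) | COC(O[Si](C)(C)C(C)(C)C)=Cc1c(OCc2ccccc2)cc(OCOC)cc1OCc1ccccc1
F7 | step 4 | methyl 3-[2,6-bis(benzyloxy)-4-(methoxymethoxy)phenyl]-4-(tert-butyldimethylsilyloxy)benzoate | COC(=O)c1ccc(O[Si](C)(C)C(C)(C)C)c(-c2c(OCc3ccccc3)cc(OCOC)cc2OCc2ccccc2)c1
F8 | step 4 | methyl 3-[2,6-bis(benzyloxy)-4-(methoxymethoxy)phenyl]-4-hydroxybenzoate | COC(=O)c1ccc(O)c(-c2c(OCc3ccccc3)cc(OCOC)cc2OCc2ccccc2)c1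
F9 | step 9 | analogue of 17 with iodine replaced by a 1-ethoxyvinyl group | COc1ccc(-c2cc(=O)c3c(OCc4ccccc4)cc(OCc4ccccc4)cc3o2)cc1-c1c(OCc2ccccc2)cc(O)c(C(=C)OCC)c1OCc1ccccc1
F10 | step 9 | analogue of 17 with iodine replaced by an acetyl group | COc1ccc(-c2cc(=O)c3c(OCc4ccccc4)cc(OCc4ccccc4)cc3o2)cc1-c1c(OCc2ccccc2)cc(O)c(C(C)=O)c1OCc1ccccc1
F11 | step 9 | analogue of 17 with iodine replaced by an (E)-3-[4-(benzyloxy)phenyl]prop-2-enoyl group | COc1ccc(-c2cc(=O)c3c(OCc4ccccc4)cc(OCc4ccccc4)cc3o2)cc1-c1c(OCc2ccccc2)cc(O)c(C(=O)/C=C/c2ccc(OCc3ccccc3)cc2)c1OCc1ccccc1
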